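- Violet is read at 100 min, 48.0 min beyond the last blue reading, and its charge is the blue charge, so my task is to carry the blue curve forward. Substrate is the limiting reagent.

| setting | blue | green | amber | violet |
|---|---|---|---|---|
| substrate | 200 mM | 80.0 mM | 200 mM | 200 mM |
| coupling partner | 500 mM | 380 mM | 1000 mM | 500 mM |
| free catalyst | 0.400 mM | 0.400 mM | 0.400 mM | 0.400 mM |
| time |  |  |  | 100 min |

- blue run (time / min: [product] / mM): 2.1: 10; 4.7: 34; 10: 60; 23: 106; 52: 171
- green run (time / min: [product] / mM): 2.1: 10; 4.7: 11; 10: 23; 23: 46; 52: 66
- amber run (time / min: [product] / mM): 2.1: 15; 4.7: 32; 10: 69; 23: 134; 52: 184

(readings scatter by 3 mM)

- how the opening rate goes with [substrate] round the charge of the blue run: the exponent of the rate at two percent of substrate gone to product (one fixed amount of product, the same in the runs compared)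
- how the opening rate goes with [coupling partner] round the charge of the blue run: the exponent of the rate at two percent of substrate gone to product
- the green run starts with 120 mM less of substrate and of coupling partner than the blue run, and with no product. Compared where both hold the same amount of substrate, once fifteen percent of what the green run was charged with has turned into product, is the green run faster, slower or alike (within a tenth)?
- product in the violet run at 100 min, as a share of the substrate charged

- Overall: substrate + coupling partner -> product, with free catalyst as catalyst.
- Constant volume, constant temperature.
- Bound and free are read together.
- An order is taken over about fifteen percent of the charge, up and down.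

- I carry one constant, k: the natural logarithm of substrate charged over substrate left, divided by time.
- The first thing to know is which reading to trust. One standard deviation is 30.0% of the first blue reading, and k shifts roughly in proportion, so that reading is of little use.
- At the last blue reading the same scatter moves k by 5.36%, and the violet share then lies between 97.1% and 98.0%.
- The green run changes the substrate level, but it also holds less coupling partner, so it tests the two together. The last green reading, from charges of 80.0 mM substrate and 380 mM coupling partner, gives 0.0335 min⁻¹, which is 0.903 of the blue value.
- The coupling partner matters weakly. The last amber reading, with the charge doubled, gives 0.0486 min⁻¹, which is 1.31 times the blue value.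
- So k, the pseudo-first-order constant of the blue run taken from its last reading, is 0.0371 min⁻¹. My violet share is 97.6%.
- The forecast says: “The runs read well as first order in substrate.” It gives an order in substrate of 1 (0.8 to 1.15), an order in coupling partner of 0.37 (0.15 to 0.6), green and blue alike, and a violet share of 97% (93.5% to 99%). My share stands a little above its figure, inside its range.
- The simulation gives orders of 0.92 and 0.35, green and blue alike, and a violet share of 97.4%.

    free catalyst + substrate + coupling partner → product + free catalyst (1950 L² mol⁻² min⁻¹)
    free catalyst + impurity → spent catalyst
    substrate + coupling partner ⇌ idle substrate-reagent adduct, settled at all times (7.470 L mol⁻¹)

- On violet, k gives 97.6% against 97.4%. On green, first-order decay at k puts a quarter of the green charge turned at 7.75 min against 7.85 min. The order in coupling partner stands at 0.35 because substrate and coupling partner bind into the idle substrate-reagent adduct, and the same run without that binding gives 1.0.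

The readings come from a simulation from invented constants; the scatter is artificial.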